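**Retrosynthetic overview**
1. Rings B and C are finished last: the pterocarpan (C6a, C11a) comes from a 2'-hydroxyisoflavone by asymmetric transfer hydrogenation with dynamic kinetic resolution, then acid closure of ring C (O11–C11a).
2. The isoflavone is cut at the future C6a–C6b bond (Suzuki coupling) into a 3-iodochromone carrying rings A, B and F and an arylboronate carrying rings D and E.
3. Ring E (O1'–C2'(CH3)2–C3'H(OH)–C4'H2, fused to C9–C10 of ring D) is cut at C4'–C3'. It is closed by an enantioselective cobalt carbene-radical 1,6-C–H alkylation of an aryl aldehyde tosylhydrazone whose ortho oxygen carries the open chain C(CH3)2–CH2–OMOM.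
4. Enabling feature: C2' of ring E is quaternary (two methyl groups, no hydrogen) and lies between the ring D ether oxygen and C3'. A carbene on the carbon attached to C10 therefore has no 1,5-hydrogen and reaches the oxygen-activated C3'–H by 1,6-transfer; the gem-dimethyl group also pre-folds the chain.
5. Ring order: F (chromenylation), then B as a chromone; separately E (key step); then union, reduction of B and closure of C. Rings A and D come from bought arenes.

Key step: step 5

Remark: the target is read from its SMILES as the (6aR,11aR)-pterocarpan with a (3'R)-carbinol in ring E; compounds 1, 3, 10 and 11 are taken as commercially available.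

**Step 1**
Reactants: 1 2-methylpropane-1,2-diol
Product: 2 1-(methoxymethoxy)-2-methylpropan-2-ol
Conditions: MOMCl (1.0 equiv), iPr2NEt, CH2Cl2, 0 °C
Reagents that add atoms: chloromethyl methyl ether (MOMCl), COCCl
Why: Williamson-type O-alkylation (MOM protection) should take place at the primary hydroxyl much faster than at the tertiary one, which stays free as the nucleophile for step 2.

**Step 2**
Reactants: 2 1-(methoxymethoxy)-2-methylpropan-2-ol; 3 3-bromo-2,6-difluorobenzaldehyde
Product: 4 3-bromo-2-fluoro-6-{[1-(methoxymethoxy)-2-methylpropan-2-yl]oxy}benzaldehyde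
Conditions: NaH, THF, 0 °C; then 3, −20 → 0 °C
Reagents that add atoms: none
Why: Nucleophilic aromatic substitution (SNAr) activated by the ortho formyl group; the bulky tertiary alkoxide should attack the fluorine flanked by CHO and H (C6) and not the one wedged between CHO and Br, and the new alkoxy group deactivates the ring towards a second substitution.

**Step 3**
Reactants: 4 3-bromo-2-fluoro-6-{[1-(methoxymethoxy)-2-methylpropan-2-yl]oxy}benzaldehyde
Product: 5 3-bromo-2-tert-butoxy-6-{[1-(methoxymethoxy)-2-methylpropan-2-yl]oxy}benzaldehyde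
Conditions: KOtBu (1.2 equiv), THF, 0 → 25 °C
Reagents that add atoms: potassium tert-butoxide, CC(C)(C)[O-].[K+]
Why: A second SNAr at the remaining formyl-activated fluorine; the tert-butyl ether is chosen because its oxygen-bound carbon carries no hydrogen (nothing for the carbene of step 5 to abstract in a 1,5-fashion) and because acid removes it later.

**Step 4**
Reactants: 5 3-bromo-2-tert-butoxy-6-{[1-(methoxymethoxy)-2-methylpropan-2-yl]oxy}benzaldehyde
Product: 6 N'-[(E)-(3-bromo-2-tert-butoxy-6-{[1-(methoxymethoxy)-2-methylpropan-2-yl]oxy}phenyl)methylidene]-4-methylbenzenesulfonohydrazide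
Conditions: TsNHNH2, MeOH, 25 °C
Reagents that add atoms: 4-methylbenzenesulfonohydrazide (TsNHNH2), Cc1ccc(cc1)S(=O)(=O)NN
Why: Condensation of the aldehyde with tosylhydrazide should give the bench-stable N-tosylhydrazone, the diazo precursor for a Bamford–Stevens-type release.

**Step 5**
Reactants: 6 N'-[(E)-(3-bromo-2-tert-butoxy-6-{[1-(methoxymethoxy)-2-methylpropan-2-yl]oxy}phenyl)methylidene]-4-methylbenzenesulfonohydrazide
Product: 8 (3R)-6-bromo-5-tert-butoxy-3-(methoxymethoxy)-2,2-dimethyl-3,4-dihydro-2H-chromene, via aryldiazomethane 7 (not isolated)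
Conditions: [Co(Por*)] (2 mol %; divalent cobalt complex of a D2-symmetric chiral amidoporphyrin of the 3,5-DitBu-ChenPhyrin type, ligand antipode that leads to 3R), Cs2CO3, 1,4-dioxane, 40 °C
Reagents that add atoms: none
Why: Proposed new method: base releases aryldiazomethane 7, which the divalent cobalt porphyrin converts (loss of N2) into a cobalt-bound benzylic carbene radical; since the atom five positions away (C2') is quaternary and the tert-butyl ether offers only primary C–H bonds, the radical should abstract the oxygen-activated C3'–H by 1,6-hydrogen atom transfer, and the resulting α-alkoxy radical should close ring E by homolytic substitution at the Co–C4' bond (6-exo-tet), forming the C4'–C3' bond and returning the catalyst. The closest known reactions are the enantioselective cobalt-metalloradical 1,5-C–H alkylations of tosylhydrazone-derived aryldiazomethanes, which give five-membered rings, and the achiral cobalt-porphyrin 1,6-hydrogen-transfer cyclisations that give piperidines. The new C3' stereocentre is set in the ring-closing radical substitution inside the chiral cavity of the porphyrin (catalyst control; the planar radical makes the step enantioconvergent). The step needs site selectivity for C3'–H over the more numerous methyl C–H bonds and chemoselectivity against carbene dimerisation; the first should be secured by the weaker, hydridic α-alkoxy C–H bond and the gem-dimethyl fold, the second by slow release of 7 at 40 °C.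

**Step 6**
Reactants: 8 (3R)-6-bromo-5-tert-butoxy-3-(methoxymethoxy)-2,2-dimethyl-3,4-dihydro-2H-chromene
Product: 9 2-[(3R)-5-tert-butoxy-3-(methoxymethoxy)-2,2-dimethyl-3,4-dihydro-2H-chromen-6-yl]-4,4,5,5-tetramethyl-1,3,2-dioxaborolane
Conditions: B2pin2, Pd(dppf)Cl2 (3 mol %), KOAc, 1,4-dioxane, 90 °C
Reagents that add atoms: bis(pinacolato)diboron, CC1(C)OB(OC1(C)C)B1OC(C)(C)C(C)(C)O1
Why: Miyaura borylation of the aryl bromide; the ethers, the acetal and the stereocentre are inert to KOAc and the palladium catalyst.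

**Step 7**
Reactants: 10 1-(2,4-dihydroxyphenyl)ethan-1-one; 11 3-methylbut-2-enal
Product: 12 1-(5-hydroxy-2,2-dimethyl-2H-chromen-6-yl)ethan-1-one
Conditions: pyridine, 140 °C (sealed tube)
Reagents that add atoms: none
Why: Base-mediated chromenylation: C-alkylation of the resorcinol at the carbon between the two oxygens by the enal, dehydration to an ortho-quinone methide and oxa-6π electrocyclisation should give ring F, with the chelated 2-OH left free.

**Step 8**
Reactants: 12 1-(5-hydroxy-2,2-dimethyl-2H-chromen-6-yl)ethan-1-one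
Product: 13 (2E)-3-(dimethylamino)-1-(5-hydroxy-2,2-dimethyl-2H-chromen-6-yl)prop-2-en-1-one
Conditions: N,N-dimethylformamide dimethyl acetal, toluene, 90 °C
Reagents that add atoms: N,N-dimethylformamide dimethyl acetal, COC(OC)N(C)C
Why: Condensation of the methyl ketone with the amide acetal should give the enaminone, which supplies the future C6 carbon.

**Step 9**
Reactants: 13 (2E)-3-(dimethylamino)-1-(5-hydroxy-2,2-dimethyl-2H-chromen-6-yl)prop-2-en-1-one
Product: 14 3-iodo-8,8-dimethyl-4H,8H-pyrano[2,3-f]chromen-4-one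
Conditions: iodine (1.5 equiv), MeOH, 25 °C
Reagents that add atoms: iodine, [I][I]
Why: Iodine-mediated cyclisation of a 2-hydroxyaryl enaminone: α-iodination, attack of the phenol on the iminium carbon and loss of dimethylamine should give the 3-iodochromone (ring B at the chromone level).

**Step 10**
Reactants: 9 2-[(3R)-5-tert-butoxy-3-(methoxymethoxy)-2,2-dimethyl-3,4-dihydro-2H-chromen-6-yl]-4,4,5,5-tetramethyl-1,3,2-dioxaborolane; 14 3-iodo-8,8-dimethyl-4H,8H-pyrano[2,3-f]chromen-4-one
Product: 15 3-[(3R)-5-tert-butoxy-3-(methoxymethoxy)-2,2-dimethyl-3,4-dihydro-2H-chromen-6-yl]-8,8-dimethyl-4H,8H-pyrano[2,3-f]chromen-4-one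
Conditions: Pd(dppf)Cl2 (5 mol %), Na2CO3 (2 M aq.), DME, 80 °C
Reagents that add atoms: none
Why: Suzuki–Miyaura coupling should join the two halves at C3 of the chromone, the future C6a–C6b bond.

**Step 11**
Reactants: 15 3-[(3R)-5-tert-butoxy-3-(methoxymethoxy)-2,2-dimethyl-3,4-dihydro-2H-chromen-6-yl]-8,8-dimethyl-4H,8H-pyrano[2,3-f]chromen-4-one
Product: 16 3-[(3R)-3,5-dihydroxy-2,2-dimethyl-3,4-dihydro-2H-chromen-6-yl]-8,8-dimethyl-4H,8H-pyrano[2,3-f]chromen-4-one
Conditions: HCl (4 M in 1,4-dioxane), MeOH, 40 °C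
Reagents that add atoms: none
Why: Acid cleavage of the aryl tert-butyl ether (SN1/E1) and acetal exchange of the MOM group in one operation; the chromone and the chromene conjugated to it should tolerate methanolic HCl.

**Step 12**
Reactants: 16 3-[(3R)-3,5-dihydroxy-2,2-dimethyl-3,4-dihydro-2H-chromen-6-yl]-8,8-dimethyl-4H,8H-pyrano[2,3-f]chromen-4-one
Product: 19 target: (6aR,11aR)-pterocarpan with a 2,2-dimethyl-2H-pyran fused at C3–C4 (oxygen on C3) and a (3'R)-3'-hydroxy-2',2'-dimethyl-3',4'-dihydro-2H-pyran fused at C9–C10 (oxygen on C9), via isoflavanone 17 (not isolated), via cis-isoflavan-4-ol 18 (not isolated)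
Conditions: RuCl(p-cymene)[(R,R)-TsDPEN] (5 mol %), HCO2H/Et3N (5:2), EtOAc, 40 °C; then HCl (aq.), EtOH, 25 °C, one pot
Reagents that add atoms: none
Why: Asymmetric transfer hydrogenation of Noyori–Ikariya type: conjugate reduction gives the configurationally labile isoflavanone 17, whose ketone is reduced under dynamic kinetic resolution to the cis-(3R,4R)-alcohol 18 (catalyst control of both centres); acid then ionises the para-alkoxy-stabilised benzylic alcohol and the 2'-phenol closes ring C, necessarily cis, giving 6aR,11aR and leaving the ring E carbinol untouched.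

**Compound list**
1 | 2-methylpropane-1,2-diol | CC(C)(O)CO | starting material
2 | 1-(methoxymethoxy)-2-methylpropan-2-ol | COCOCC(C)(C)O | intermediate
3 | 3-bromo-2,6-difluorobenzaldehyde | O=Cc1c(F)ccc(Br)c1F | starting material
4 | 3-bromo-2-fluoro-6-{[1-(methoxymethoxy)-2-methylpropan-2-yl]oxy}benzaldehyde | O=Cc1c(F)c(Br)ccc1OC(C)(C)COCOC | intermediate
5 | 3-bromo-2-tert-butoxy-6-{[1-(methoxymethoxy)-2-methylpropan-2-yl]oxy}benzaldehyde | O=Cc1c(OC(C)(C)C)c(Br)ccc1OC(C)(C)COCOC | intermediate
6 | N'-[(E)-(3-bromo-2-tert-butoxy-6-{[1-(methoxymethoxy)-2-methylpropan-2-yl]oxy}phenyl)methylidene]-4-methylbenzenesulfonohydrazide | Cc1ccc(cc1)S(=O)(=O)N/N=C/c1c(OC(C)(C)C)c(Br)ccc1OC(C)(C)COCOC | intermediate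
7 | 1-bromo-2-tert-butoxy-3-(diazomethyl)-4-{[1-(methoxymethoxy)-2-methylpropan-2-yl]oxy}benzene | [N-]=[N+]=Cc1c(OC(C)(C)C)c(Br)ccc1OC(C)(C)COCOC | intermediate (not isolated)
8 | (3R)-6-bromo-5-tert-butoxy-3-(methoxymethoxy)-2,2-dimethyl-3,4-dihydro-2H-chromene | Brc1ccc2c(c1OC(C)(C)C)C[C@@H](OCOC)C(C)(C)O2 | intermediate
9 | 2-[(3R)-5-tert-butoxy-3-(methoxymethoxy)-2,2-dimethyl-3,4-dihydro-2H-chromen-6-yl]-4,4,5,5-tetramethyl-1,3,2-dioxaborolane | CC1(C)OB(OC1(C)C)c1ccc2c(c1OC(C)(C)C)C[C@@H](OCOC)C(C)(C)O2 | intermediate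
10 | 1-(2,4-dihydroxyphenyl)ethan-1-one | CC(=O)c1ccc(O)cc1O | starting material
11 | 3-methylbut-2-enal | CC(C)=CC=O | starting material
12 | 1-(5-hydroxy-2,2-dimethyl-2H-chromen-6-yl)ethan-1-one | CC(=O)c1ccc2OC(C)(C)C=Cc2c1O | intermediate
13 | (2E)-3-(dimethylamino)-1-(5-hydroxy-2,2-dimethyl-2H-chromen-6-yl)prop-2-en-1-one | CN(C)/C=C/C(=O)c1ccc2OC(C)(C)C=Cc2c1O | intermediate
14 | 3-iodo-8,8-dimethyl-4H,8H-pyrano[2,3-f]chromen-4-one | O=c1c(I)coc2c1ccc1OC(C)(C)C=Cc12 | intermediate
15 | 3-[(3R)-5-tert-butoxy-3-(methoxymethoxy)-2,2-dimethyl-3,4-dihydro-2H-chromen-6-yl]-8,8-dimethyl-4H,8H-pyrano[2,3-f]chromen-4-one | O=c1c(-c2ccc3c(c2OC(C)(C)C)C[C@@H](OCOC)C(C)(C)O3)coc2c1ccc1OC(C)(C)C=Cc12 | intermediate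
16 | 3-[(3R)-3,5-dihydroxy-2,2-dimethyl-3,4-dihydro-2H-chromen-6-yl]-8,8-dimethyl-4H,8H-pyrano[2,3-f]chromen-4-one | O=c1c(-c2ccc3c(c2O)C[C@@H](O)C(C)(C)O3)coc2c1ccc1OC(C)(C)C=Cc12 | intermediate
17 | 3-[(3R)-3,5-dihydroxy-2,2-dimethyl-3,4-dihydro-2H-chromen-6-yl]-8,8-dimethyl-2,3-dihydro-4H,8H-pyrano[2,3-f]chromen-4-one (both C3 epimers, interconverting) | O=C1C(c2ccc3c(c2O)C[C@@H](O)C(C)(C)O3)COc2c1ccc1OC(C)(C)C=Cc12 | intermediate (not isolated)
18 | (3R,4R)-3-[(3R)-3,5-dihydroxy-2,2-dimethyl-3,4-dihydro-2H-chromen-6-yl]-8,8-dimethyl-3,4-dihydro-2H,8H-pyrano[2,3-f]chromen-4-ol (cis) | CC1(C)C=Cc2c(ccc3c2OC[C@@H](c4ccc5c(c4O)C[C@@H](O)C(C)(C)O5)[C@H]3O)O1 | intermediate (not isolated)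
19 | CNP0126417.1, (6aR,11aR,3'R)-pterocarpan with fused dimethylpyran (ring F) and hydroxydimethyldihydropyran (ring E) | CC1(C)C=Cc2c(ccc3c2OC[C@H]2c4ccc5c(c4O[C@@H]32)C[C@@H](O)C(C)(C)O5)O1 | target

**Step count and risks**
Total step count: 12. Longest linear sequence: 9 steps (steps 1–6, 10, 11, 12).

Steps most likely to fail:

Step 5 (Proposed new method). The cobalt-bound carbene radical may dimerise to azine or stilbene instead of abstracting hydrogen. The C3' radical may fragment by loss of the aryloxyl group. Ring closure at the crowded 2,6-disubstituted benzylic centre may be slow or poorly face-selective. The fallback uses known chemistry, closes the same C4'–C3' bond by ring-closing metathesis, sets out from compound 3 and comes back at compound 8. Compound 3 is treated with the sodium alkoxide of 2-methylbut-3-en-2-ol (NaH, THF) to give 3-bromo-2-fluoro-6-[(2-methylbut-3-en-2-yl)oxy]benzaldehyde F1. KOtBu then gives 3-bromo-2-tert-butoxy-6-[(2-methylbut-3-en-2-yl)oxy]benzaldehyde F2. Wittig methylenation (Ph3PCH3Br, KOtBu, THF) gives 1-bromo-2-tert-butoxy-3-ethenyl-4-[(2-methylbut-3-en-2-yl)oxy]benzene F3. Ring-closing metathesis with the second-generation Grubbs catalyst (CH2Cl2, 40 °C) should close ring E as 6-bromo-5-tert-butoxy-2,2-dimethyl-2H-chromene F4. Jacobsen epoxidation with (R,R)-(salen)MnCl, NaOCl and 4-phenylpyridine N-oxide should give (3R,4R)-6-bromo-5-tert-butoxy-3,4-epoxy-2,2-dimethyl-3,4-dihydro-2H-chromene F5. LiBHEt3 (THF, 0 °C) should open the epoxide at the benzylic carbon to (3R)-6-bromo-5-tert-butoxy-2,2-dimethyl-3,4-dihydro-2H-chromen-3-ol F6, and MOMCl/iPr2NEt returns compound 8.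

Step 3. tert-Butoxide may add to the formyl group and trigger hydride-transfer side reactions, or substitution at the carbon wedged between CHO and Br may be too slow. The fallback sets out from compound 4 and comes back at compound 5. Fluoride is displaced by the small hydroxide ion (KOH, DMSO–water, 60 °C) to give 3-bromo-2-hydroxy-6-{[1-(methoxymethoxy)-2-methylpropan-2-yl]oxy}benzaldehyde F7. The phenol is then O-tert-butylated under neutral conditions with N,N-dimethylformamide di-tert-butyl acetal (toluene, 80 °C). The tert-butyl–oxygen bond is thus made by alkylation at oxygen and not by SNAr at the hindered ring carbon.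

Step 2. Substitution may occur at the wrong fluorine (poor site selectivity), or twice. The fallback sets out from compound 2 and comes back at compound 4. The sodium alkoxide of 2 is reacted with symmetrical 2,6-difluorobenzaldehyde, which has only one monosubstitution product, to give 2-fluoro-6-{[1-(methoxymethoxy)-2-methylpropan-2-yl]oxy}benzaldehyde F8. Electrophilic bromination with NBS (MeCN, 0 °C), directed para to the ether oxygen and ortho to fluorine, then places the bromine and returns compound 4.

**Further compounds**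
F1 | step 5 | 3-bromo-2-fluoro-6-[(2-methylbut-3-en-2-yl)oxy]benzaldehyde | O=Cc1c(F)c(Br)ccc1OC(C)(C)C=C
F2 | step 5 | 3-bromo-2-tert-butoxy-6-[(2-methylbut-3-en-2-yl)oxy]benzaldehyde | O=Cc1c(OC(C)(C)C)c(Br)ccc1OC(C)(C)C=C
F3 | step 5 | 1-bromo-2-tert-butoxy-3-ethenyl-4-[(2-methylbut-3-en-2-yl)oxy]benzene | C=Cc1c(OC(C)(C)C)c(Br)ccc1OC(C)(C)C=C
F4 | step 5 | 6-bromo-5-tert-butoxy-2,2-dimethyl-2H-chromene | Brc1ccc2OC(C)(C)C=Cc2c1OC(C)(C)C
F5 | step 5 | (3R,4R)-6-bromo-5-tert-butoxy-3,4-epoxy-2,2-dimethyl-3,4-dihydro-2H-chromene | Brc1ccc2c(c1OC(C)(C)C)[C@H]3O[C@H]3C(C)(C)O2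
F6 | step 5 | (3R)-6-bromo-5-tert-butoxy-2,2-dimethyl-3,4-dihydro-2H-chromen-3-ol | Brc1ccc2c(c1OC(C)(C)C)C[C@@H](O)C(C)(C)O2
F7 | step 3 | 3-bromo-2-hydroxy-6-{[1-(methoxymethoxy)-2-methylpropan-2-yl]oxy}benzaldehyde | O=Cc1c(O)c(Br)ccc1OC(C)(C)COCOC
F8 | step 2 | 2-fluoro-6-{[1-(methoxymethoxy)-2-methylpropan-2-yl]oxy}benzaldehyde | O=Cc1c(F)cccc1OC(C)(C)COCOC
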